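**Plan**

- Retrosynthesis: the ring A enone is taken back to a C3 carbinol and the aryl ether to a C11 alcohol plus isofraxidin. The C9–H/C7=C8 array is taken back to an 8-en-7-one hydrazone, which comes from the 11-nor 7-en-9-one 13 by adding C11 at C9 and moving the oxygen from C9 to C7. Enone 13 is cut at C5–C10 and C7=C8 to the open-chain keto-enal 10.
- Enabling feature: C12–C8–C9–C10–C15 of ring B is a pentan-3-one unit (C9 is its carbonyl carbon once C11 is removed). Its two α-carbons C10 and C8 face the three-carbon enal unit C5–C6–C7 across ring B. C10 is also a ring A atom, so the Michael bond C5–C10 closes ring A and the aldol condensation at C7=C8 closes ring B; the quaternary C4 leaves the enal without γ-hydrogens.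
- Forward: pentan-3-one and acrolein give the C3 aldehyde; reverse prenylation makes C3–C4; cross-metathesis adds C6–C7 as the enal. Ring A and then ring B close in one flask. C11 is added to C9, the oxygen is moved to C7 and removed with return of the C7=C8 alkene, the coumarin is attached, and ring A is oxidised.
- Stereochemistry: C3 (R) is set by reagent-controlled prenylboration. C5 and C10 are relayed from C3 in the chair Michael transition state of the key step. C9 is relayed from the decalin by facial hydride attack on the C7 hydrazone and suprafacial diazene hydrogen transfer. The C3 carbinol is oxidised at the end.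

Key step: step 5

Remark: drimane numbering is used for all compounds, also the open-chain ones (C1–C10 ring carbons, C11 = CH2O, C12 = methyl on C8, C15 = methyl on C10). The SMILES of the target is read as H5 trans and H9 cis to the C10 methyl, with C11 axial. (−)-Ipc2BH, 3-methylbuta-1,2-diene, stannane 14 and isofraxidin 22 are taken as commercial.

Step 1
Reactants: 1 pentan-3-one; 2 acrolein
Product: 5 4-methyl-5-oxoheptanal (racemic), via enamine 3 (not isolated), via adduct enamine 4 (not isolated)
Conditions: pyrrolidine, p-TsOH (cat.), PhH, reflux (Dean–Stark); then 2, MeCN, 0 °C → rt; then AcOH, NaOAc, H2O, rt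
Reagents that add atoms: none
Why: Stork enamine Michael addition, in which the CH(CH3) carbon of enamine 3 adds to acrolein and mild aqueous acid hydrolyses adduct 4 to the 1,5-keto aldehyde; the new stereocentre (future C10) is left racemic because step 5 makes it planar.

Step 2
Reactants: 5 4-methyl-5-oxoheptanal
Product: 7 (7R)-7-hydroxy-4,8,8-trimethyldec-9-en-3-one (both C4 epimers), via borinate 6 (not isolated)
Conditions: (−)-Ipc2BH, 3-methylbuta-1,2-diene, THF, −25 °C (gives (−)-Ipc2B-prenyl); then 5, Et2O, −78 °C; then NaOH, H2O2, 0 °C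
Reagents that add atoms: (−)-B-(3-methylbut-2-enyl)diisopinocampheylborane (CC(C)=CCB([C@H]1[C@H](C)[C@H]2C[C@@H](C1)C2(C)C)[C@H]1[C@H](C)[C@H]2C[C@@H](C1)C2(C)C)
Why: Brown allylboration with the γ,γ-dimethylallyl borane, which reacts with the aldehyde in preference to the ketone through a chair Zimmerman–Traxler transition state with allyl transposition, builds the quaternary C4 with its vinyl group and should set C3 as R by reagent control (Si-face attack of the reagent from (+)-α-pinene, as for the parent allyl reagent).

Step 3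
Reactants: 7 (7R)-7-hydroxy-4,8,8-trimethyldec-9-en-3-one
Product: 8 (7R)-7-(tert-butyldimethylsilyloxy)-4,8,8-trimethyldec-9-en-3-one
Conditions: TBSOTf, 2,6-lutidine, CH2Cl2, −78 → 0 °C
Reagents that add atoms: tert-butyldimethylsilyl trifluoromethanesulfonate (CC(C)(C)[Si](C)(C)OS(=O)(=O)C(F)(F)F)
Why: silylation of the hindered secondary alcohol with the silyl triflate under non-nucleophilic base traps the open hydroxy ketone (not its hemiketal) and gives the bulky equatorial control group for step 5.

Step 4
Reactants: 8 (7R)-7-(tert-butyldimethylsilyloxy)-4,8,8-trimethyldec-9-en-3-one; 9 (E)-but-2-enal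
Product: 10 (2E,5R)-5-(tert-butyldimethylsilyloxy)-4,4,8-trimethyl-9-oxoundec-2-enal
Conditions: second-generation Hoveyda–Grubbs catalyst (5–10 mol %), 9 (5 equiv), CH2Cl2, 45 °C
Reagents that add atoms: none
Why: olefin cross-metathesis of the hindered, non-dimerising vinyl group with the enal partner should give the E-enal with loss of propene, while ketone and silyl ether are inert to the ruthenium carbene.

Step 5
Reactants: 10 (2E,5R)-5-(tert-butyldimethylsilyloxy)-4,4,8-trimethyl-9-oxoundec-2-enal
Product: 13 3-(tert-butyldimethylsilyloxy)-11-nordrim-7-en-9-one (trans-fused; OTBS cis to the C10 methyl), via Michael adduct 11 (not isolated), via aldol 12 (not isolated)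
Conditions: KOt-Bu (0.3 equiv), t-BuOH/THF 1:4, 0.01 M, 0 → 50 °C
Reagents that add atoms: none
Why: Catalytic tert-butoxide equilibrates the enolates of ketone 10, and only the more substituted C10 enolate can reach the enal β-carbon C5 through a six-membered chair, so a 6-(enolexo)-exo-trig Michael addition forms C5–C10 and ring A (11); the C7 aldehyde set free in this way is then attacked by the C8 enolate of the same ketone in a 6-(enolendo)-exo-trig aldol closure of ring B (12), and E1cB loss of water gives the C7=C8 enone 13. The closest known reaction type is the Robinson-type Michael/aldol-condensation cascade in its [3+3] form, in which one ketone uses both α-carbons against the β-carbon and the carbonyl carbon of an enal. C5 is controlled by the C3 silyloxy stereocentre: in the chair the OTBS group and the enal chain both sit equatorial, which exposes one face of C5. C10 is controlled by the axial C4 methyl, which forces the planar enolate carbon C9 into the equatorial site and the small C10 methyl into the axial one, so that the fusion should be trans; both C10 epimers of 10 converge because C10 is planar in the enolate. Regioselectivity needs no protecting device, since C8 to C5 would require an eight-membered ring and C6 to C9 a four-membered one, and the quaternary C4 leaves the enal without γ-hydrogens. The irreversible dehydration is expected to pull the congested Michael equilibrium forward, and high dilution suppresses intermolecular aldol reactions of the enal.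

Step 6
Reactants: 13 3-(tert-butyldimethylsilyloxy)-11-nordrim-7-en-9-one; 14 tributyl[(methoxymethoxy)methyl]stannane
Product: 15 9-hydroxy-11-(methoxymethoxy)-3-(tert-butyldimethylsilyloxy)drim-7-ene (C9 configuration not controlled)
Conditions: 14, n-BuLi, THF, −78 °C; then 13, −78 → −40 °C; aq. NH4Cl
Reagents that add atoms: none
Why: tin–lithium exchange gives the α-alkoxymethyl lithium reagent, which should add 1,2 to the hindered α-methyl enone as other small organolithiums do with 2,6,6-trisubstituted cyclohexenones; the C9 configuration is irrelevant because C9 becomes sp2 in step 7.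

Step 7
Reactants: 15 9-hydroxy-11-(methoxymethoxy)-3-(tert-butyldimethylsilyloxy)drim-7-ene
Product: 16 11-(methoxymethoxy)-3-(tert-butyldimethylsilyloxy)drim-8-en-7-one
Conditions: pyridinium chlorochromate (C5H5NH[CrO3Cl]), 4 Å molecular sieves, CH2Cl2, rt
Reagents that add atoms: pyridinium chlorochromate ([O-][Cr](=O)(=O)Cl.c1cc[nH+]cc1)
Why: Babler–Dauben oxidative transposition, in which the chromate ester of the tertiary allylic alcohol undergoes a [3,3] shift to C7 and is oxidised there, gives the 8-en-7-one with C11 already on C9; the C7–C8 σ-bond from step 5 is kept.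

Step 8
Reactants: 16 11-(methoxymethoxy)-3-(tert-butyldimethylsilyloxy)drim-8-en-7-one
Product: 17 7-(p-toluenesulfonylhydrazone) of 16
Conditions: TsNHNH2, EtOH, 50 °C
Reagents that add atoms: p-toluenesulfonohydrazide (Cc1ccc(cc1)S(=O)(=O)NN)
Why: condensation at the C7 carbonyl, which has an unhindered CH2 neighbour, should proceed as for other α-methyl cyclohexenones.

Step 9
Reactants: 17 7-(p-toluenesulfonylhydrazone) of 16
Product: 20 11-(methoxymethoxy)-3-(tert-butyldimethylsilyloxy)drim-7-ene (H9 cis to the C10 methyl; C11 axial), via N-borylhydrazine 18 (not isolated), via allylic diazene 19 (not isolated)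
Conditions: catecholborane, CHCl3, 0 °C; then NaOAc·3H2O, reflux
Reagents that add atoms: none
Why: catecholborane reduction of the α,β-unsaturated tosylhydrazone (reductive 1,3-transposition) delivers hydride axially to C7 on the face away from the C10 methyl, and the resulting diazene on the methyl face passes its hydrogen suprafacially to C9 with loss of N2, which restores C7=C8 and sets H9 cis to the C10 methyl, as in steroidal 4-en-3-one hydrazones that give the 5β-hydrogen.

Step 10
Reactants: 20 11-(methoxymethoxy)-3-(tert-butyldimethylsilyloxy)drim-7-ene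
Product: 21 drim-7-ene-3,11-diol (3-OH cis to the C10 methyl; H5 trans; H9 cis)
Conditions: HCl (3 M in MeOH), 40 °C
Reagents that add atoms: none
Why: acidic methanolysis cleaves the methoxymethyl acetal and the silyl ether in one operation under conditions that should not protonate the trisubstituted alkene.

Step 11
Reactants: 21 drim-7-ene-3,11-diol; 22 isofraxidin (7-hydroxy-6,8-dimethoxycoumarin)
Product: 23 7-[(3-hydroxydrim-7-en-11-yl)oxy]-6,8-dimethoxycoumarin
Conditions: PPh3, DIAD, toluene/THF, 0 → 60 °C
Reagents that add atoms: none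
Why: Mitsunobu etherification of the acidic phenol should occur only at the primary C11 alcohol, since the C3 carbinol next to the gem-dimethyl carbon is too hindered to form the oxyphosphonium ion; no stereocentre is touched.

Step 12
Reactants: 23 7-[(3-hydroxydrim-7-en-11-yl)oxy]-6,8-dimethoxycoumarin
Product: 25 7-[(3-oxodrima-1,7-dien-11-yl)oxy]-6,8-dimethoxycoumarin (CNP0330704.1), via ketone 24 (not isolated)
Conditions: IBX (4 equiv), DMSO, 80 °C
Reagents that add atoms: none
Why: IBX oxidises the alcohol to the C3 ketone and then dehydrogenates it through its enol, which can form only towards C2 because C4 is quaternary, so the C1=C2 enone results and the quaternary C10 stops further oxidation.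

**Compound list**

1 | pentan-3-one | CCC(=O)CC | starting material
2 | acrolein (prop-2-enal) | C=CC=O | starting material
3 | 1-(pent-2-en-3-yl)pyrrolidine | CC=C(CC)N1CCCC1 | intermediate
4 | 4-methyl-5-(pyrrolidin-1-yl)hept-5-enal | CC=C(N1CCCC1)C(C)CCC=O | intermediate
5 | 4-methyl-5-oxoheptanal (racemic) | CCC(=O)C(C)CCC=O | intermediate
6 | diisopinocampheylborinate of 7 | CCC(=O)C(C)CC[C@@H](OB([C@H]1[C@H](C)[C@H]2C[C@@H](C1)C2(C)C)[C@H]1[C@H](C)[C@H]2C[C@@H](C1)C2(C)C)C(C)(C)C=C | intermediate
7 | (7R)-7-hydroxy-4,8,8-trimethyldec-9-en-3-one (both C4 epimers) | CCC(=O)C(C)CC[C@@H](O)C(C)(C)C=C | intermediate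
8 | (7R)-7-(tert-butyldimethylsilyloxy)-4,8,8-trimethyldec-9-en-3-one | CCC(=O)C(C)CC[C@@H](O[Si](C)(C)C(C)(C)C)C(C)(C)C=C | intermediate
9 | (E)-but-2-enal (crotonaldehyde) | C/C=C/C=O | starting material
10 | (2E,5R)-5-(tert-butyldimethylsilyloxy)-4,4,8-trimethyl-9-oxoundec-2-enal | CCC(=O)C(C)CC[C@@H](O[Si](C)(C)C(C)(C)C)C(C)(C)/C=C/C=O | intermediate
11 | 2-[2,2,6-trimethyl-6-propanoyl-3-(tert-butyldimethylsilyloxy)cyclohexyl]acetaldehyde (ring A closed; H5 trans and OTBS cis to the C10 methyl) | CCC(=O)[C@]1(C)CC[C@@H](O[Si](C)(C)C(C)(C)C)C(C)(C)[C@H]1CC=O | intermediate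
12 | 7-hydroxy-3-(tert-butyldimethylsilyloxy)-11-nordriman-9-one (C7 and C8 not defined) | CC1C(O)C[C@@H]2C(C)(C)[C@H](O[Si](C)(C)C(C)(C)C)CC[C@@]2(C)C1=O | intermediate
13 | 3-(tert-butyldimethylsilyloxy)-11-nordrim-7-en-9-one (trans-fused; OTBS cis to the C10 methyl) | CC1=CC[C@@H]2C(C)(C)[C@H](O[Si](C)(C)C(C)(C)C)CC[C@@]2(C)C1=O | intermediate
14 | tributyl[(methoxymethoxy)methyl]stannane | CCCC[Sn](CCCC)(CCCC)COCOC | starting material
15 | 9-hydroxy-11-(methoxymethoxy)-3-(tert-butyldimethylsilyloxy)drim-7-ene (C9 not controlled) | CC1=CC[C@@H]2C(C)(C)[C@H](O[Si](C)(C)C(C)(C)C)CC[C@@]2(C)C1(O)COCOC | intermediate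
16 | 11-(methoxymethoxy)-3-(tert-butyldimethylsilyloxy)drim-8-en-7-one | COCOCC1=C(C)C(=O)C[C@@H]2C(C)(C)[C@H](O[Si](C)(C)C(C)(C)C)CC[C@@]12C | intermediate
17 | 7-(p-toluenesulfonylhydrazone) of 16 | COCOCC1=C(C)C(=NNS(=O)(=O)c3ccc(C)cc3)C[C@@H]2C(C)(C)[C@H](O[Si](C)(C)C(C)(C)C)CC[C@@]12C | intermediate
18 | C7 N-(catecholboryl)-N'-tosylhydrazine (nitrogen on the face of the C10 methyl) | COCOCC1=C(C)[C@H](N(NS(=O)(=O)c3ccc(C)cc3)B3Oc4ccccc4O3)C[C@@H]2C(C)(C)[C@H](O[Si](C)(C)C(C)(C)C)CC[C@@]12C | intermediate
19 | C7 allylic diazene | COCOCC1=C(C)[C@H](N=N)C[C@@H]2C(C)(C)[C@H](O[Si](C)(C)C(C)(C)C)CC[C@@]12C | intermediate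
20 | 11-(methoxymethoxy)-3-(tert-butyldimethylsilyloxy)drim-7-ene (H9 cis to the C10 methyl; C11 axial) | COCOC[C@H]1C(C)=CC[C@@H]2C(C)(C)[C@H](O[Si](C)(C)C(C)(C)C)CC[C@]21C | intermediate
21 | drim-7-ene-3,11-diol (3-OH cis to the C10 methyl; H5 trans; H9 cis) | OC[C@H]1C(C)=CC[C@@H]2C(C)(C)[C@H](O)CC[C@]21C | intermediate
22 | isofraxidin (7-hydroxy-6,8-dimethoxycoumarin) | COc1cc2ccc(=O)oc2c(OC)c1O | starting material
23 | 7-[(3-hydroxydrim-7-en-11-yl)oxy]-6,8-dimethoxycoumarin | COc1cc2ccc(=O)oc2c(OC)c1OC[C@H]1C(C)=CC[C@@H]2C(C)(C)[C@H](O)CC[C@]21C | intermediate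
24 | 7-[(3-oxodrim-7-en-11-yl)oxy]-6,8-dimethoxycoumarin | COc1cc2ccc(=O)oc2c(OC)c1OC[C@H]1C(C)=CC[C@@H]2C(C)(C)C(=O)CC[C@]21C | intermediate
25 | 7-{[(5S,9S,10R)-3-oxodrima-1,7-dien-11-yl]oxy}-6,8-dimethoxycoumarin (CNP0330704.1) | COc1cc2ccc(=O)oc2c(OC)c1OC[C@H]1C(C)=CC[C@@H]2C(C)(C)C(=O)C=C[C@]21C | target

**Count and risks**

Total steps: 12. Longest linear sequence: 12 (from pentan-3-one 1 to 25).

Step 5. What may go wrong: the Michael closure makes the most congested bond of the skeleton (C5–C10, next to the quaternary C4). It may be slow enough for intermolecular aldol oligomerisation of the enal to compete, and the 1,3-relay from C3 or the trans/cis selection at C10 may be weak. Fallback, from 8 back to 16: cross-metathesis of 8 with methyl acrylate (second-generation Hoveyda–Grubbs catalyst, CH2Cl2, 40 °C) should give the methyl enoate F1. NaOMe in MeOH at reflux then runs a reversible Michael addition followed by Claisen acylation of C8 by the ester; the stabilised enolate of the trans-fused 8-methyl-7,9-dione F2 is the thermodynamic sink. Trimethyl orthoformate, MeOH and catalytic camphorsulfonic acid should give the less hindered C7 methyl enol ether F3. Addition of the lithium reagent from 14 and n-BuLi to the C9 carbonyl and dilute HCl work-up (Stork–Danheiser transposition) gives 16.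

Step 9. What may go wrong: hydride delivery to the C7 hydrazone from the wrong face, or incomplete suprafacial hydrogen transfer, would give the C9 epimer or alkene isomers. Fallback, from 13 back to 21: nucleophilic epoxidation of 13 (H2O2, NaOH, MeOH, 0 °C) on the face away from the C10 methyl gives the epoxy ketone F4. Wharton transposition (N2H4·H2O, AcOH, MeOH) gives the 8-en-7-ol F5 with the hydroxyl axial and anti to the C10 methyl. KH and Bu3SnCH2I give the stannylmethyl ether F6. n-BuLi (THF, −78 °C) triggers the Still–Wittig [2,3] shift, which delivers CH2OH to C9 on the face of the C7 oxygen and moves the alkene to C7=C8, giving the primary alcohol F7. HCl in MeOH removes the silyl group to give 21.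

Step 11. What may go wrong: the redox condensation may stall at the axial, β-branched C11 carbinol with a phenol that carries two ortho methoxy groups, so that the betaine is consumed by hydrazide alkylation instead. Fallback, from 21 back to 23: selective sulfonylation of the primary alcohol (Tf2O, 2,6-di-tert-butylpyridine, CH2Cl2, −78 °C) gives the primary triflate F8, which is displaced by the cesium salt of 22 (Cs2CO3, DMF, rt) to give 23.

Further compounds
F1 | step 5 | methyl (2E,5R)-5-(tert-butyldimethylsilyloxy)-4,4,8-trimethyl-9-oxoundec-2-enoate | CCC(=O)C(C)CC[C@@H](O[Si](C)(C)C(C)(C)C)C(C)(C)/C=C/C(=O)OC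
F2 | step 5 | 3-(tert-butyldimethylsilyloxy)-11-nordrimane-7,9-dione (trans-fused; C8 enolisable) | CC1C(=O)C[C@@H]2C(C)(C)[C@H](O[Si](C)(C)C(C)(C)C)CC[C@@]2(C)C1=O
F3 | step 5 | 7-methoxy-3-(tert-butyldimethylsilyloxy)-11-nordrim-7-en-9-one | CC1=C(OC)C[C@@H]2C(C)(C)[C@H](O[Si](C)(C)C(C)(C)C)CC[C@@]2(C)C1=O
F4 | step 9 | 7,8-epoxy-3-(tert-butyldimethylsilyloxy)-11-nordriman-9-one (epoxide anti to the C10 methyl) | C[C@]12O[C@H]1C[C@@H]1C(C)(C)[C@H](O[Si](C)(C)C(C)(C)C)CC[C@@]1(C)C2=O
F5 | step 9 | 3-(tert-butyldimethylsilyloxy)-11-nordrim-8-en-7-ol (7-OH anti to the C10 methyl) | CC1=C[C@]2(C)CC[C@@H](O[Si](C)(C)C(C)(C)C)C(C)(C)[C@H]2C[C@@H]1O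
F6 | step 9 | 7-[(tributylstannyl)methoxy]-3-(tert-butyldimethylsilyloxy)-11-nordrim-8-ene | CC1=C[C@]2(C)CC[C@@H](O[Si](C)(C)C(C)(C)C)C(C)(C)[C@H]2C[C@@H]1OC[Sn](CCCC)(CCCC)CCCC
F7 | step 9 | 3-(tert-butyldimethylsilyloxy)drim-7-en-11-ol (H9 cis to the C10 methyl) | OC[C@H]1C(C)=CC[C@@H]2C(C)(C)[C@H](O[Si](C)(C)C(C)(C)C)CC[C@]21C
F8 | step 11 | 3-hydroxydrim-7-en-11-yl trifluoromethanesulfonate | O=S(=O)(OC[C@H]1C(C)=CC[C@@H]2C(C)(C)[C@H](O)CC[C@]21C)C(F)(F)F
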